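**Retrosynthetic overview**
1. Target (ring B as quinone) ⇐ its hydroquinone by mild oxidation ⇐ (3S,4S)-cis-isoflavan-4-ol tribenzyl ether by one hydrogenolysis (C4–OH and three O-benzyl groups).
2. cis-Isoflavan-4-ol ⇐ isoflavone by asymmetric transfer hydrogenation with dynamic kinetic resolution, which sets C3 as S.
3. Isoflavone ⇐ ring-A 2-bromoaroyl chloride + ring-B arylacetaldehyde in one flask: C-acylation makes C3–C4, enolate O-arylation makes O1–C8a. Ring C (the pyran ring) is the only ring formed; rings A and B are bought as benzene rings.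
4. Enabling feature: C4, the benzylic carbon of ring C, is bonded to C4a and therefore ortho to C8a. At the ketone level it is the acylating carbon for C3, turns C3–C2–O1 into an enolate whose oxygen is O1, activates the C8a–Br bond, and makes C3 epimerisable for the resolution before it is reduced back to CH2.
5. Fragments: aroyl chloride from methyl 3-hydroxy-4,5-dimethoxybenzoate (4 steps); arylacetaldehyde from 2,3-dimethoxyphenol (5 steps).

Key step: step 10

Remark: chroman numbering is used (O1, C2, C3, C4, C4a, C5 to C8, C8a), with ring A the benzo ring, ring C the pyran ring and ring B the quinone ring; the SMILES fixes C3 as S, and both starting materials are taken to be commercial.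

**Route**

Step 1
Reactants: 1 2,3-dimethoxyphenol
Product: 2 2,3-dimethoxy-1,4-benzoquinone
Conditions: (KSO3)2NO (2.2 equiv), KH2PO4, H2O/MeOH, 0 °C to rt
Reagents that add atoms: potassium nitrosodisulfonate, [K+].[K+].[O]N(S(=O)(=O)[O-])S(=O)(=O)[O-]
Why: Teuber oxidation of a phenol with a free para position should give the para-quinone, the only para site being unsubstituted.

Step 2
Reactants: 2 2,3-dimethoxy-1,4-benzoquinone
Product: 4 1,4-bis(benzyloxy)-2,3-dimethoxybenzene, via 2,3-dimethoxyhydroquinone 3 (not isolated)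
Conditions: Na2S2O4, THF/H2O, rt; then BnBr, K2CO3, Bu4NI (cat.), 60 °C, same flask, N2
Reagents that add atoms: benzyl bromide, BrCc1ccccc1
Why: Reductive alkylation of a quinone (dithionite reduction, then Williamson etherification of both phenoxides) should give the bis-benzyl ether, benzyl being chosen because it leaves in the final hydrogenolysis.

Step 3
Reactants: 4 1,4-bis(benzyloxy)-2,3-dimethoxybenzene
Product: 6 2,5-bis(benzyloxy)-3,4-dimethoxybenzaldehyde, via aryl iminium chloride 5 (not isolated)
Conditions: POCl3, DMF, 0 °C to 70 °C; then aq. NaOAc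
Reagents that add atoms: N,N-dimethylformamide, CN(C)C=O; water, O
Why: Vilsmeier–Haack formylation of the twofold-symmetric tetra-alkoxybenzene can only occur at one of its two equivalent free positions (ortho to OBn, para to OMe), so no regiochemical question arises.

Step 4
Reactants: 6 2,5-bis(benzyloxy)-3,4-dimethoxybenzaldehyde
Product: 7 1,4-bis(benzyloxy)-2,3-dimethoxy-5-(2-methoxyethenyl)benzene (E/Z mixture)
Conditions: MeOCH2PPh3Cl, KOtBu, THF, 0 °C to rt
Reagents that add atoms: (methoxymethyl)triphenylphosphonium chloride, COC[P+](c1ccccc1)(c1ccccc1)c1ccccc1.[Cl-]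
Why: Wittig methoxymethylenation adds the carbon that becomes C2, and the alkene geometry is irrelevant because both isomers hydrolyse to the same aldehyde.

Step 5
Reactants: 7 1,4-bis(benzyloxy)-2,3-dimethoxy-5-(2-methoxyethenyl)benzene
Product: 8 2-[2,5-bis(benzyloxy)-3,4-dimethoxyphenyl]acetaldehyde
Conditions: 2 M HCl, THF, 40 °C; used at once
Reagents that add atoms: water, O
Why: Acid hydrolysis of the enol ether (protonation at the benzylic carbon, hydration, loss of methanol) should give the homologated arylacetaldehyde, whose oxygen is the future O1, while benzyl aryl ethers survive dilute acid.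

Step 6
Reactants: 9 methyl 3-hydroxy-4,5-dimethoxybenzoate
Product: 10 methyl 2-bromo-3-hydroxy-4,5-dimethoxybenzoate
Conditions: NBS (1.0 equiv), i-Pr2NH (10 mol %), CH2Cl2, 0 °C
Reagents that add atoms: N-bromosuccinimide, O=C1CCC(=O)N1Br
Why: Amine-mediated ortho-selective electrophilic bromination of a phenol should deliver bromine to the only free position ortho to OH (also para to the 5-methoxy group), the carbon that becomes C8a.

Step 7
Reactants: 10 methyl 2-bromo-3-hydroxy-4,5-dimethoxybenzoate
Product: 11 methyl 3-(benzyloxy)-2-bromo-4,5-dimethoxybenzoate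
Conditions: BnBr, K2CO3, DMF, 60 °C
Reagents that add atoms: benzyl bromide, BrCc1ccccc1
Why: Williamson etherification protects the future 8-OH as a benzyl ether that should survive acid chloride formation, copper catalysis and transfer hydrogenation.

Step 8
Reactants: 11 methyl 3-(benzyloxy)-2-bromo-4,5-dimethoxybenzoate
Product: 12 3-(benzyloxy)-2-bromo-4,5-dimethoxybenzoic acid
Conditions: LiOH, THF/MeOH/H2O, 50 °C; then 1 M HCl
Reagents that add atoms: lithium hydroxide, [Li+].[OH-]
Why: Saponification of the methyl ester, to which the aryl bromide and the ethers are inert.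

Step 9
Reactants: 12 3-(benzyloxy)-2-bromo-4,5-dimethoxybenzoic acid
Product: 13 3-(benzyloxy)-2-bromo-4,5-dimethoxybenzoyl chloride
Conditions: (COCl)2, DMF (cat.), CH2Cl2, 0 °C to rt; evaporated, used crude
Reagents that add atoms: oxalyl chloride, ClC(=O)C(Cl)=O
Why: Acid chloride formation through the catalytic Vilsmeier-type chloroiminium species raises C4 to the acylating level needed in step 10.

Step 10
Reactants: 13 3-(benzyloxy)-2-bromo-4,5-dimethoxybenzoyl chloride; 8 2-[2,5-bis(benzyloxy)-3,4-dimethoxyphenyl]acetaldehyde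
Product: 15 8-(benzyloxy)-3-[2,5-bis(benzyloxy)-3,4-dimethoxyphenyl]-6,7-dimethoxy-4H-chromen-4-one, via bromoaryl keto aldehyde 14 (not isolated)
Conditions: MgCl2 (2 equiv), Et3N (2.5 equiv), MeCN, 0 °C, slow addition of 8, then rt; then CuI (10 mol %), 1,10-phenanthroline (20 mol %), Cs2CO3 (2 equiv), 80 °C, same flask
Reagents that add atoms: none
Why: Proposed new method: MgCl2/Et3N soft enolisation of the acidic alpha-aryl aldehyde 8 gives a magnesium enolate that is acylated at carbon by 13 (C3–C4), C- over O-acylation being secured by the chelated magnesium enolate of keto aldehyde 14 as the thermodynamic sink into which any enol ester is funnelled by acyl transfer, and the enolate oxygen of 14 (O1) then displaces bromide at C8a, ortho to the new ketone, by copper-catalysed Ullmann-type O-arylation (oxidative addition of CuI assisted by the ortho carbonyl, then C–O reductive elimination). The closest known reaction types are the Grohe–Heitzer cycloaracylation of enamino esters with ortho-halobenzoyl chlorides to 4-quinolones, the MgCl2/amine C-acylation of active methylene compounds with acid chlorides, and the copper-catalysed cyclisation of 1-(2-bromoaryl)-1,3-diketones to chromones and flavones; what is new is their union on an aldehyde enolate, which should give a 2-unsubstituted isoflavone. Ring C closes as a six-membered ring by intramolecular O-arylation, the (Z)-enolate oxygen attacking the C–Br carbon in a 6-exo aromatic substitution, and the 4-pyranone formed makes the closure irreversible. No stereocentre is formed, because C3 becomes sp2 here and is set in step 11. The selectivities needed are C-acylation at C3 (chelation, as above) and closure at C8a only, which the single bromide ortho to the acyl group enforces, while the benzyl and methyl aryl ethers are inert to both stages.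

Step 11
Reactants: 15 8-(benzyloxy)-3-[2,5-bis(benzyloxy)-3,4-dimethoxyphenyl]-6,7-dimethoxy-4H-chromen-4-one
Product: 17 (3S,4S)-8-(benzyloxy)-3-[2,5-bis(benzyloxy)-3,4-dimethoxyphenyl]-6,7-dimethoxychroman-4-ol, via racemic isoflavanone 16 (not isolated)
Conditions: RuCl[(S,S)-TsDPEN](p-cymene) (3 mol %), HCO2H/Et3N (5:2), EtOAc, 40 °C
Reagents that add atoms: none
Why: Noyori-type asymmetric transfer hydrogenation with dynamic kinetic resolution, a cascade known for isoflavones: Ru–H conjugate reduction gives isoflavanone 16, whose C3–H epimerises under Et3N faster than the ketone is reduced, so the (S,S)-catalyst should reduce only the (3S)-ketone from the face anti to ring B, giving C4 = S by catalyst control and C3 = S (cis) by the resolution.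

Step 12
Reactants: 17 (3S,4S)-8-(benzyloxy)-3-[2,5-bis(benzyloxy)-3,4-dimethoxyphenyl]-6,7-dimethoxychroman-4-ol
Product: 19 5-[(3S)-8-hydroxy-6,7-dimethoxy-3,4-dihydro-2H-chromen-3-yl]-2,3-dimethoxycyclohexa-2,5-diene-1,4-dione, via hydroquinone 18 (not isolated)
Conditions: H2 (1 atm), Pd/C (10 %), EtOAc/EtOH/AcOH (10:10:1), rt; filtered under Ar, solvent changed to Et2O; then Ag2O (1.05 equiv), Na2SO4, 0 °C, 15 min
Reagents that add atoms: none
Why: Catalytic hydrogenolysis should cleave the three benzyl ethers and the doubly activated benzylic C4–OH (para-methoxy, ortho-ether oxygen) without breaking any bond to C3, and the ring-B hydroquinone, far easier to oxidise than the ring-A phenol, should then be converted by Ag2O into the quinone with C3 still S.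

**Compound list**
1 | 2,3-dimethoxyphenol | COc1cccc(O)c1OC | starting material
2 | 2,3-dimethoxy-1,4-benzoquinone | COC1=C(OC)C(=O)C=CC1=O | intermediate
3 | 2,3-dimethoxybenzene-1,4-diol (not isolated) | COc1c(O)ccc(O)c1OC | intermediate
4 | 1,4-bis(benzyloxy)-2,3-dimethoxybenzene | COc1c(OCc2ccccc2)ccc(OCc2ccccc2)c1OC | intermediate
5 | N-{[2,5-bis(benzyloxy)-3,4-dimethoxyphenyl]methylidene}-N-methylmethanaminium chloride (not isolated) | C[N+](C)=Cc1cc(OCc2ccccc2)c(OC)c(OC)c1OCc1ccccc1.[Cl-] | intermediate
6 | 2,5-bis(benzyloxy)-3,4-dimethoxybenzaldehyde | O=Cc1cc(OCc2ccccc2)c(OC)c(OC)c1OCc1ccccc1 | intermediate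
7 | 1,4-bis(benzyloxy)-2,3-dimethoxy-5-(2-methoxyethenyl)benzene (E/Z mixture) | COC=Cc1cc(OCc2ccccc2)c(OC)c(OC)c1OCc1ccccc1 | intermediate
8 | 2-[2,5-bis(benzyloxy)-3,4-dimethoxyphenyl]acetaldehyde | O=CCc1cc(OCc2ccccc2)c(OC)c(OC)c1OCc1ccccc1 | intermediate
9 | methyl 3-hydroxy-4,5-dimethoxybenzoate | COC(=O)c1cc(O)c(OC)c(OC)c1 | starting material
10 | methyl 2-bromo-3-hydroxy-4,5-dimethoxybenzoate | COC(=O)c1cc(OC)c(OC)c(O)c1Br | intermediate
11 | methyl 3-(benzyloxy)-2-bromo-4,5-dimethoxybenzoate | COC(=O)c1cc(OC)c(OC)c(OCc2ccccc2)c1Br | intermediate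
12 | 3-(benzyloxy)-2-bromo-4,5-dimethoxybenzoic acid | OC(=O)c1cc(OC)c(OC)c(OCc2ccccc2)c1Br | intermediate
13 | 3-(benzyloxy)-2-bromo-4,5-dimethoxybenzoyl chloride | O=C(Cl)c1cc(OC)c(OC)c(OCc2ccccc2)c1Br | intermediate
14 | 3-[3-(benzyloxy)-2-bromo-4,5-dimethoxyphenyl]-2-[2,5-bis(benzyloxy)-3,4-dimethoxyphenyl]-3-oxopropanal (racemic, held as its enolate, not isolated) | O=CC(C(=O)c1cc(OC)c(OC)c(OCc2ccccc2)c1Br)c1cc(OCc2ccccc2)c(OC)c(OC)c1OCc1ccccc1 | intermediate
15 | 8-(benzyloxy)-3-[2,5-bis(benzyloxy)-3,4-dimethoxyphenyl]-6,7-dimethoxy-4H-chromen-4-one | O=c1c(-c2cc(OCc3ccccc3)c(OC)c(OC)c2OCc2ccccc2)coc2c(OCc3ccccc3)c(OC)c(OC)cc12 | intermediate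
16 | 8-(benzyloxy)-3-[2,5-bis(benzyloxy)-3,4-dimethoxyphenyl]-6,7-dimethoxychroman-4-one (racemic, epimerising, not isolated) | O=C1C(c2cc(OCc3ccccc3)c(OC)c(OC)c2OCc2ccccc2)COc2c(OCc3ccccc3)c(OC)c(OC)cc21 | intermediate
17 | (3S,4S)-8-(benzyloxy)-3-[2,5-bis(benzyloxy)-3,4-dimethoxyphenyl]-6,7-dimethoxychroman-4-ol | O[C@H]1[C@@H](c2cc(OCc3ccccc3)c(OC)c(OC)c2OCc2ccccc2)COc2c(OCc3ccccc3)c(OC)c(OC)cc21 | intermediate
18 | (3S)-3-(2,5-dihydroxy-3,4-dimethoxyphenyl)-6,7-dimethoxychroman-8-ol (not isolated) | COc1c(O)cc([C@H]2COc3c(O)c(OC)c(OC)cc3C2)c(O)c1OC | intermediate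
19 | 5-[(3S)-8-hydroxy-6,7-dimethoxy-3,4-dihydro-2H-chromen-3-yl]-2,3-dimethoxycyclohexa-2,5-diene-1,4-dione | COC1=C(OC)C(=O)C([C@H]2COc3c(cc(OC)c(OC)c3O)C2)=CC1=O | target

**Step count**
Total: 12 steps. Longest linear sequence: 8 steps (steps 1 to 5, then 10 to 12).

**Steps most likely to fail, with fallbacks**

Step 10 (proposed new method). O-acylation or self-aldol condensation of the aldehyde enolate may outrun C-acylation, or the O-arylation at the hindered, electron-rich C8a–Br bond may stall. The fallback uses known chemistry, sets out from 8 and 13, and separates the two events. Condensation of 8 with morpholine (MgSO4, toluene, rt) should give the enamine (E)-4-{2-[2,5-bis(benzyloxy)-3,4-dimethoxyphenyl]ethenyl}morpholine F1. Stork C-acylation of F1 with 13 (Et3N, CH2Cl2, 0 °C to rt) should give the enaminone 1-[3-(benzyloxy)-2-bromo-4,5-dimethoxyphenyl]-2-[2,5-bis(benzyloxy)-3,4-dimethoxyphenyl]-3-(morpholin-4-yl)prop-2-en-1-one F2. Hydrolysis (1 M HCl, THF) should give 14, now isolated as its enol, and a separate copper-catalysed cyclisation (CuI, 1,10-phenanthroline, Cs2CO3, DMF, 80 °C) comes back to the route at 15.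

Step 6. Bromination may occur para to the hydroxyl, at the position between the ester and the 5-methoxy group, instead of ortho. The fallback sets out from 9 and replaces electrophilic substitution by directed metalation. MOMCl and i-Pr2NEt (CH2Cl2) should give methyl 3-(methoxymethoxy)-4,5-dimethoxybenzoate F3. TMPMgCl·LiCl (THF, 0 °C) should magnesiate the position flanked by the ester and the chelating MOM ether, giving chlorido[2-(methoxycarbonyl)-6-(methoxymethoxy)-4,5-dimethoxyphenyl]magnesium F4. Quenching with BrCl2C–CCl2Br should give methyl 2-bromo-3-(methoxymethoxy)-4,5-dimethoxybenzoate F5, and HCl in MeOH removes the MOM group and comes back to the route at 10.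

Step 12. Acid-promoted dehydration of the benzylic alcohol to the isoflav-3-ene, followed by unselective hydrogenation, would erode the C3 configuration; over-oxidation of the ring-A phenol is the second hazard. The fallback sets out from 17 and removes the C4 oxygen by a radical path that cannot touch C3. NaH, CS2, then MeI (THF, 0 °C) should give the xanthate O-[(3S,4S)-8-(benzyloxy)-3-[2,5-bis(benzyloxy)-3,4-dimethoxyphenyl]-6,7-dimethoxychroman-4-yl] S-methyl carbonodithioate F6; C3–H is trans to the xanthate, so syn-elimination is not available. Barton–McCombie reduction (Bu3SnH, AIBN, toluene, 80 °C) should give (3S)-8-(benzyloxy)-3-[2,5-bis(benzyloxy)-3,4-dimethoxyphenyl]-6,7-dimethoxychroman F7. Neutral hydrogenolysis (H2, Pd/C, EtOAc) comes back to the route at 18, which is oxidised as in step 12.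

**Further compounds**
F1 | step 10 | (E)-4-{2-[2,5-bis(benzyloxy)-3,4-dimethoxyphenyl]ethenyl}morpholine | O1CCN(CC1)/C=C/c1cc(OCc2ccccc2)c(OC)c(OC)c1OCc1ccccc1
F2 | step 10 | 1-[3-(benzyloxy)-2-bromo-4,5-dimethoxyphenyl]-2-[2,5-bis(benzyloxy)-3,4-dimethoxyphenyl]-3-(morpholin-4-yl)prop-2-en-1-one | O=C(C(=CN1CCOCC1)c1cc(OCc2ccccc2)c(OC)c(OC)c1OCc1ccccc1)c1cc(OC)c(OC)c(OCc2ccccc2)c1Br
F3 | step 6 | methyl 3-(methoxymethoxy)-4,5-dimethoxybenzoate | COCOc1cc(C(=O)OC)cc(OC)c1OC
F4 | step 6 | chlorido[2-(methoxycarbonyl)-6-(methoxymethoxy)-4,5-dimethoxyphenyl]magnesium | COCOc1c([Mg]Cl)c(C(=O)OC)cc(OC)c1OC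
F5 | step 6 | methyl 2-bromo-3-(methoxymethoxy)-4,5-dimethoxybenzoate | COCOc1c(Br)c(C(=O)OC)cc(OC)c1OC
F6 | step 12 | O-[(3S,4S)-8-(benzyloxy)-3-[2,5-bis(benzyloxy)-3,4-dimethoxyphenyl]-6,7-dimethoxychroman-4-yl] S-methyl carbonodithioate | CSC(=S)O[C@H]1[C@@H](c2cc(OCc3ccccc3)c(OC)c(OC)c2OCc2ccccc2)COc2c(OCc3ccccc3)c(OC)c(OC)cc21
F7 | step 12 | (3S)-8-(benzyloxy)-3-[2,5-bis(benzyloxy)-3,4-dimethoxyphenyl]-6,7-dimethoxychroman | C1[C@@H](c2cc(OCc3ccccc3)c(OC)c(OC)c2OCc2ccccc2)COc2c(OCc3ccccc3)c(OC)c(OC)cc21
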